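The readings stem from a simulated flask with made-up constants.

75.7 % of the starting material that had left the north-west run by 20.0 min stood there as target. I carried this number forward as the target share, the usual selectivity: target divided by starting material consumed up to that time.

| setting | north-west | west | flask |
|---|---|---|---|
| starting material | 0.87 M | 1.4 M | 0.62 M |
| reagent | 0.744 M | 0.744 M | 0.744 M |
| remark | run made earlier | run made earlier |  |
| time |  |  | 20 min |

| run | time / min | target / % | starting material / % |
|---|---|---|---|
| north-west | 1.33 | 25.6 | 68.5 |
| north-west | 4.00 | 47.4 | 42.1 |
| north-west | 6.00 | 54.5 | 30.6 |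
| north-west | 10.0 | 63.0 | 19.9 |
| north-west | 15.0 | 66.5 | 12.5 |
| north-west | 20.0 | 68.3 | 9.8 |
| north-west | 25.0 | 70.1 | 7.2 |
| west | 1.33 | 28.6 | 66.0 |
| west | 4.00 | 47.6 | 42.1 |
| west | 6.00 | 51.8 | 35.1 |
| west | 10.0 | 53.5 | 27.5 |
| west | 15.0 | 53.1 | 23.1 |
| west | 20.0 | 51.5 | 19.9 |
| west | 25.0 | 52.9 | 17.9 |

(readings scatter by 0.5 percentage points)

- amount of target in percent of the starting material charged, at 4.0 min, 10 min and 20 min

- the earlier runs were read with a standard deviation of 0.5 percentage points

At 4.00 min both runs had kept the same fraction of starting material, 42.1 % and 42.1 %, and showed target shares of 81.9 % and 82.2 %, although their charges were 0.87 M and 1.4 M, but I read this as a crossing of the two courses and not as indifference to the charge, since the west run had more target than the north-west run at 1.33 min, 28.6 % against 25.6 %, and less at 6.00 min, 51.8 % against 54.5 %. Later the west run lagged, and its c(target) stood near 0.721 M at 20.0 min. If one target takes one reagent, that left c(reagent) at 0.0230 M, which made reagent the limiting reagent there.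

My first way to the flask at 20 min was a straight line in the charge through the two runs, which reached 76.2 %. My second way multiplied the target share by the consumption, taking the flask's starting material left from the north-west run, since the flask has 0.744 M of reagent for 0.62 M of starting material; this gave 68.3 %. They parted by 7.9 points, and the line was the one that cheated: at that share it needed 101 % of the charge consumed, which is more than was charged. Its slope also came from the west run, whose c(reagent) left was less than the 0.150 M of the north-west run. I therefore committed to the north-west course, 47.4 %, 63.0 % and 68.3 %.

The forecast, which stands above my figure at the last time, gave 47.5 %, 68 % and 76 %, with the words “Reagent therefore limits target” among its grounds. The flask gave 45.3 %, 62.0 % and 69.5 %.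

    starting material + reagent → target, rate k1*[starting material]^1.5*[reagent]^0.5 (k = 0.00580 L mol⁻¹ s⁻¹)
    starting material ⇌ dormant form (K = 3.60, k = 7.70 × 10⁻⁴ s⁻¹)

Both steps were running in the flask from the start: by 2.00 min it held 30.8 % target and 7.15 % dormant form, and by 10.0 min 62.0 % and 18.5 %, with starting material down to 19.5 %. By 20.0 min target had reached 69.5 % and dormant form 21.8 %, with 42.1 % of the reagent's own charge left. The flask's target share then came to 76.1 % against my 75.7 %, and the same quotient in the west run at 20.0 min, with c(reagent) at 0.0230 M, reads 64.3 %.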